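The numbers in the tables are calculated on assumed constants; the scatter is artificial.

A one-step world, starting material plus dissolved gas to target, ends with the whole charge as target; the spring run ends at 83 % with 0 % starting material left.

| setting | spring | midnight | flask |
|---|---|---|---|
| starting material | 0.24 M | 0.36 M | 0.48 M |
| gas phase | 17 mM (held) | 17 mM (held) | 17 mM (held) |
| remark | run made earlier | run made earlier |  |
| time |  |  | 6.0 h |

| run | time / h | target / % | starting material / % |
|---|---|---|---|
| spring | 1.33 | 52 | 38 |
| spring | 2.50 | 72 | 16 |
| spring | 4.00 | 82 | 3 |
| spring | 5.00 | 82 | 0 |
| spring | 6.00 | 83 | 0 |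
| midnight | 1.33 | 49 | 43 |
| midnight | 2.50 | 69 | 19 |
| midnight | 4.00 | 77 | 6 |
| midnight | 5.00 | 78 | 2 |
| midnight | 6.00 | 82 | 1 |

(scatter of a reading: 1.5 percentage points)

- at the start none of the gas phase is in solution

- ash: doubling the transfer coefficient of the gas phase, all else as stated
- cedar: doubling the saturation concentration of gas phase, all else as stated

- amount of target at 6.0 h, in percent of the starting material charged
- concentration of dissolved gas in solution at 40 min, in percent of saturation
- the change that raises the amount of target at 6.0 h, in percent of the starting material charged most ("none" if none brings more than 2 percentage points) (ash / cedar / none)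
- amount of target at 6.0 h, in percent of the starting material charged, after cedar

The smaller reagent in solution is dissolved gas, 17 mM at saturation against 0.48 M of starting material in the flask. I therefore write its balance in quasi-steady state, crossing in equal to reaction away:

dissolved gas / saturation = 1 / (1 + starting material / H)

Integrated, this makes ln(charge/left) + (charge − left)/H equal in both runs at one time. The readings at 1.33 h give

H = 0.456 M

This is the half-supply charge, the amount of starting material at which dissolved gas stands at half saturation.

I assume the lost share goes to a side step that ignores dissolved gas. Averaged over a run, the loss then goes as 1 + charge/(2H). The end reading of the spring run gives a loss at full supply of 13.5 %, which puts the flask at 79.4 %.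

The weak link is that single reading, with its scatter of 1.5 percentage points. The midnight run gives 12.9 %, and the mean of the two is 13.2 %, so I commit to

target at 6.0 h = 79.9 %

Cedar leaves H as it is and raises the supply by a factor 2, so in my reckoning it divides the loss by that factor: 89.9 %. Ash sets H to 0.912 M: 83.3 %. I choose cedar, gaining 10 points against 3.4 points.

The forecast says 82 %, 59 % of saturation at 40 min, best none, and 83 % after cedar, on the ground: “Selectivity stays about 0.83–0.84 throughout, regardless of time or dissolved gas”. I differ from it by letting the loss grow with charge.

    gas phase ⇌ dissolved gas, rate k1*(csat - [dissolved gas]) (kL = 0.00560 s⁻¹)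
    starting material → side product A (k = 2.90 × 10⁻⁵ s⁻¹)
    starting material + target → side product B (k = 3.10 × 10⁻⁵ L mol⁻¹ s⁻¹)
    starting material + dissolved gas → target (k = 0.0140 L mol⁻¹ s⁻¹)

The flask gives 77.7 %, 53.7 % of saturation at 40 min, best cedar, and 87.5 % after cedar. Cedar brings 9.8 points and ash 3.2 points. At 3.00 h the flask holds 12.6 % starting material, for which the half-supply charge 0.456 M gives 88.3 % of saturation, and the flask stands at 86.4 %. For a neighbour flask, alike but charged with 0.29 M of starting material, the same reckoning gives 82.6 % target at 6.0 h, and that neighbour flask holds 82.0 %.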